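## Analysis of the target

Compound 18 is an open-chain bis(bibenzyl) with four benzene rings and no other ring. Ring A (a 3-hydroxyphenyl group) and ring B (1,4-disubstituted) are joined by a CH2CH2 bridge, and ring C and ring D by a second one. The two halves are held together by a single diaryl ether oxygen running from ring B C4 to ring C C3. Ring C carries its bridge at C1, the ether oxygen at C3 and a hydroxyl at C4, while ring D is a catechol with the bridge next to one of the hydroxyls (1,2,3-pattern). There is no stereocentre, so the problem is purely one of constitution. The four free phenols, above all the catechol of ring D and the ortho-aryloxyphenol of ring C, are easily oxidised and are best kept masked until the last step. The difficulty lies in placing the substituents correctly on three differently oxygenated rings, in forming an unsymmetrical ether next to an oxygen substituent, and in making two unfunctionalised sp3–sp3 bridges. The strategy rests on ring A: its C1 (bridge), C2–H and C3 (oxygen) reproduce C6 (with its methyl group), C5 and C4 (with its methoxy group) of pyrone 11. Pyrone C3 becomes ring A C4, and ring A C5 and C6 are the two carbons of alkyne 14.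

## Retrosynthetic reasoning

**18 back to 17.** The four O–H groups are traced back to four O–CH3 groups, cleaved together at the very end by a Lewis acid. Methyl is chosen because it survives strong base, heating to 140 °C and a dissolving metal, and because the ring A methyl ether is simply the methoxy group that pyrone 11 already carries. The oxidation-prone catechol is therefore never exposed before the last step.

**17 back to 16.** A p-tolylsulfonyl group is put back on ring A C6. It has no place in the target; it is the activating group that makes the two-carbon partner of the ring synthesis reactive enough. Its removal in the forward direction is a reductive cleavage of the ring A C–S bond.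

**16 back to 13 and 14 (through 15).** Ring A is opened at C4–C5 and at C1–C6, and the lactone bridge is restored between the carbons that become ring A C1 and C4. This is the retro form of a Diels–Alder addition followed by decarboxylation. Ring A is the only ring cut this way because it alone has the meta relationship of oxygen and carbon chain that a 4-oxygenated 6-alkylpyrone delivers; rings C and D are 1,2-dioxygenated and do not fit. The gain is that the meta pattern is inherited from 13 and needs no selection, and that the benzylic carbon of ring A becomes a pyrone side-chain carbon, which is easy to make nucleophilic.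

**13 back to 10 and 11 (through 12).** The central CH2–CH2 bond of the A–B bridge is cut. On the pyrone side the carbon is the C6 methyl group of 11, which is vinylogously acidic and gives the lithiated species 12. On the ring B side it is the benzylic bromide 10. The forward step must alkylate 12 once, at carbon, without attack on the lactone.

**10 back to 9, 8, and then 6 and 7.** The bromide comes from alcohol 9 and that from aldehyde 8 by routine functional-group changes. The diaryl ether is cut on the ring B side because there the formyl group of 7 activates the para fluorine for displacement. The hindered, electron-rich phenol 6 then only has to act as the nucleophile, and the formyl group is afterwards the handle for the bridge.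

**6 back to 5, and then 2 and 3 (through 4); 2 back to 1.** The C–D bridge is traced to the olefin 5, cut at the double bond into a benzylic phosphonium salt (2, from alcohol 1) and aldehyde 3. The benzyl ether of 3 is chosen so that one hydrogenation saturates the olefin and frees the one phenol that is needed for the ether formation.

## Alternatives that were turned down

**Alternative 1:** Ring D is made last, from a furan.
- Disconnection: the bond between the bridge-bearing carbon of ring D and its unsubstituted neighbour.
- Forward key step: the masked precursor A2 (a 2,5-dimethoxytetrahydrofuran with a dioxolane-protected acyl group at C2, the acyl chain being the four-carbon tether to ring C) is hydrolysed in aqueous acid to the open-chain dioxo aldehyde A3. The methylene next to the 1,2-diketone adds to the aldehyde carbon, and dehydration and enolisation give catechol A1.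
- For it: the catechol arrives free, so only two methyl ethers remain to be cleaved. No auxiliary group has to be removed, and the 1,2,3-pattern of ring D follows from connectivity alone.
- Against it: A2 needs a long preparation (acylation, ketalisation, oxidative dimethoxylation of the furan, hydrogenation), and the oxidation has to be done beside three electron-rich anisole-type rings. A3 has three carbonyl groups and several enolisable positions, so other aldol modes and oligomerisation compete, and the air-sensitive catechol is formed in hot acid.
- Comparison: it is stronger on protecting-group economy at the end. The chosen route instead closes its ring through a single pericyclic pathway from a stable, isolable pyrone (13), with no oxidation near electron-rich arenes.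

**Alternative 2:** Ring C is assembled by a three-plus-three condensation.
- Disconnection: the two ring C bonds that link the carbon bearing the aryloxy group and the unsubstituted carbon on the other side of the hydroxyl-bearing carbon to the two CH carbons flanking the bridge-bearing carbon.
- Forward key step: the aryloxyacetone A5 (the ketone made from the ring A–B phenol) is condensed under a strong alkoxide base with the vinamidinium salt A6, which carries the arylethyl chain at its central carbon. Two amine molecules are lost and the ring aromatises to phenol A4.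
- For it: it is the most convergent plan. Two halves of similar size are joined as ring C forms, the ring C hydroxyl ends up para to the bridge by construction, and the ether oxygen is attached by a simple O-alkylation rather than by arylation of a hindered phenol. It is shorter than the chosen route.
- Against it: the second C–C bond needs the weakly acidic methyl terminus of A5 to react after the aryloxy-substituted methylene has done so. O-cyclisation and self-condensation of A5 compete. A6 has to be made by a Vilsmeier-type formylation in the presence of a dimethoxyarene that can itself be formylated.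
- Comparison: it wins on step count and convergence. The chosen route offers a ring closure with no acid–base equilibria, and a failure mode that returns 13 unchanged rather than consuming two advanced fragments.

**Alternative 3:** Ring D is functionalised through an aryne.
- Disconnection: the ring D C1–CH2 bond and the ring D C2–O bond.
- Forward key step: 3-fluoroanisole A10 is lithiated to A11, which loses its fluorine to give 3-methoxybenzyne A9. The Grignard reagent A8, holding rings A, B and C, adds at the aryne carbon remote from the methoxy group. The arylmagnesium formed next to the methoxy group is borylated and oxidised to give phenol A7.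
- For it: the polarisation of A9 makes the 1,2,3-pattern reliable, two bonds form in one pot, no ring has to be built, and the sequence is the shortest of all.
- Against it: A8 is the most valuable fragment and must be used in excess to outrun addition of A11 to A9. Its formation from a 2-arylethyl halide is accompanied by homocoupling. The hindered 2,6-disubstituted arylmagnesium must then be borylated and oxidised cleanly.
- Comparison: it is shorter and equally secure in regiochemistry. The chosen route spends only cheap commercial compounds (11 and 14) in excess and keeps the advanced intermediate as the limiting, recoverable partner in its uncertain step.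

Key step: step 8

Assumption: aldehyde 3 is bought as the O-benzyl ether of isovanillin (otherwise one benzylation from isovanillin). Olefin 5 is carried as an E/Z mixture and cycloadduct 15 as a racemate, because both stereo-elements are destroyed in the transformation that follows.

## Route

**Step 1**
Reactants: 1 2,3-dimethoxybenzyl alcohol
Product: 2 (2,3-dimethoxybenzyl)triphenylphosphonium bromide
Conditions: Ph3P·HBr, MeCN, reflux
Reagents that add atoms: triphenylphosphine hydrobromide, [Br-].c1ccc([PH+](c2ccccc2)c2ccccc2)cc1
Why: The benzylic alcohol is protonated by the acidic phosphonium salt and displaced by triphenylphosphine (benzylic substitution assisted by the ortho-methoxy group), which gives the phosphonium salt without a separate halide.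

**Step 2**
Reactants: 2 (2,3-dimethoxybenzyl)triphenylphosphonium bromide; 3 3-(benzyloxy)-4-methoxybenzaldehyde
Product: 5 2-(benzyloxy)-4-[2-(2,3-dimethoxyphenyl)ethenyl]-1-methoxybenzene (E/Z mixture), via phosphonium ylide 4 (not isolated)
Conditions: KOtBu, THF, 0 °C to rt
Reagents that add atoms: none
Why: Wittig olefination of a semi-stabilised benzylic ylide with an aromatic aldehyde; the E/Z mixture does not matter because the double bond is saturated in step 3, and no stereocentre is formed.

**Step 3**
Reactants: 5 2-(benzyloxy)-4-[2-(2,3-dimethoxyphenyl)ethenyl]-1-methoxybenzene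
Product: 6 5-[2-(2,3-dimethoxyphenyl)ethyl]-2-methoxyphenol
Conditions: H2 (1 atm), 10% Pd/C, EtOAc–MeOH, rt
Reagents that add atoms: none
Why: Heterogeneous catalytic hydrogenation saturates the stilbene double bond and hydrogenolyses the benzyl ether in the same operation; the aryl methyl ethers are inert.

**Step 4**
Reactants: 6 5-[2-(2,3-dimethoxyphenyl)ethyl]-2-methoxyphenol; 7 4-fluorobenzaldehyde
Product: 8 4-{5-[2-(2,3-dimethoxyphenyl)ethyl]-2-methoxyphenoxy}benzaldehyde
Conditions: K2CO3, DMAc, 120 °C
Reagents that add atoms: none
Why: Nucleophilic aromatic substitution (addition–elimination) of the fluorine para to the formyl group by the phenoxide of 6; the activated aryl fluoride makes the ether bond without a metal catalyst even though the phenol is flanked by a methoxy group.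

**Step 5**
Reactants: 8 4-{5-[2-(2,3-dimethoxyphenyl)ethyl]-2-methoxyphenoxy}benzaldehyde
Product: 9 (4-{5-[2-(2,3-dimethoxyphenyl)ethyl]-2-methoxyphenoxy}phenyl)methanol
Conditions: NaBH4, MeOH–THF, 0 °C
Reagents that add atoms: none
Why: Borohydride reduction of an aromatic aldehyde to the benzylic alcohol; nothing else in the molecule is reducible under these conditions.

**Step 6**
Reactants: 9 (4-{5-[2-(2,3-dimethoxyphenyl)ethyl]-2-methoxyphenoxy}phenyl)methanol
Product: 10 2-[4-(bromomethyl)phenoxy]-4-[2-(2,3-dimethoxyphenyl)ethyl]-1-methoxybenzene
Conditions: PBr3, CH2Cl2, 0 °C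
Reagents that add atoms: phosphorus tribromide, BrP(Br)Br
Why: Bromination of a benzylic alcohol through its phosphite ester with displacement by bromide; the para-aryloxy group makes the bromide labile, so it should be used directly in step 7.

**Step 7**
Reactants: 11 4-methoxy-6-methyl-2H-pyran-2-one; 10 2-[4-(bromomethyl)phenoxy]-4-[2-(2,3-dimethoxyphenyl)ethyl]-1-methoxybenzene
Product: 13 6-[2-(4-{5-[2-(2,3-dimethoxyphenyl)ethyl]-2-methoxyphenoxy}phenyl)ethyl]-4-methoxy-2H-pyran-2-one, via lithiated pyrone 12 (not isolated)
Conditions: 11 (1.5 equiv), LiN(iPr)2 (LDA), THF, −78 °C; then 10, DMPU, −78 to −20 °C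
Reagents that add atoms: none
Why: LDA removes a proton from the C6 methyl group, which is vinylogous to the lactone carbonyl, and the extended enolate 12 is benzylated at its terminal carbon by SN2 displacement; this lateral alkylation of 11 with benzylic halides is an established reaction, and the excess of cheap anion limits a second alkylation.

**Step 8**
Reactants: 13 6-[2-(4-{5-[2-(2,3-dimethoxyphenyl)ethyl]-2-methoxyphenoxy}phenyl)ethyl]-4-methoxy-2H-pyran-2-one; 14 ethynyl p-tolyl sulfone
Product: 16 2-[2-(4-{5-[2-(2,3-dimethoxyphenyl)ethyl]-2-methoxyphenoxy}phenyl)ethyl]-4-methoxy-1-[(4-methylphenyl)sulfonyl]benzene, via bicyclic lactone cycloadduct 15 (not isolated)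
Conditions: 14 (4 equiv, added in portions), BHT (cat.), o-xylene, sealed tube, 140 °C
Reagents that add atoms: none
Why: The diene C3=C4–C5=C6 of pyrone 13, raised in energy by the C4 methoxy group, adds across C3 and C6 to the electron-poor triple bond of 14 in a normal-demand Diels–Alder reaction and gives the bridged lactone 15. Adduct 15 then loses carbon dioxide by a retro-[4+2] step, which should be fast for an alkyne adduct because it creates a benzene ring. The closest known reactions are the thermal cycloaddition–decarboxylation of 4-methoxy-6-alkyl-2-pyrones with acetylenic esters and the Diels–Alder additions of ethynyl sulfones to cyclic dienes. Ring A is the only ring closed; it is closed by an intermolecular [4+2] cycloaddition that forms both new C–C bonds (pyrone C3 to the alkyne CH, pyrone C6 to the sulfonyl-bearing carbon) in one operation, after which the lactone bridge is excised. The two bridgehead stereocentres of 15 arise as a racemate without control and vanish on aromatisation, so no stereochemical element has to be secured. The larger HOMO coefficient at C3, the β-carbon of the enol ether, should bond it to the unsubstituted alkyne carbon and place the sulfonyl group ortho to the chain, but the opposite orientation would converge on 17 in step 9. The selectivity that matters is cycloaddition over thermal oligomerisation of 14 and over conjugate addition to it; this is helped by the absence of any free OH or NH nucleophile in 13 and by portionwise addition of an excess of 14.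

**Step 9**
Reactants: 16 2-[2-(4-{5-[2-(2,3-dimethoxyphenyl)ethyl]-2-methoxyphenoxy}phenyl)ethyl]-4-methoxy-1-[(4-methylphenyl)sulfonyl]benzene
Product: 17 4-[2-(2,3-dimethoxyphenyl)ethyl]-1-methoxy-2-{4-[2-(3-methoxyphenyl)ethyl]phenoxy}benzene
Conditions: Mg turnings (excess), MeOH–THF, 50 °C
Reagents that add atoms: none
Why: Reductive desulfonylation by single-electron transfer: the radical anion of the diaryl sulfone fragments at a C–S bond and the aryl fragment is protonated by methanol. Cleavage on the ring A side is expected because it expels the more stable p-toluenesulfinate and relieves the ortho-alkyl strain; the diaryl ether and methyl ethers are not reduced by magnesium.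

**Step 10**
Reactants: 17 4-[2-(2,3-dimethoxyphenyl)ethyl]-1-methoxy-2-{4-[2-(3-methoxyphenyl)ethyl]phenoxy}benzene
Product: 18 3-[2-(4-hydroxy-3-{4-[2-(3-hydroxyphenyl)ethyl]phenoxy}phenyl)ethyl]benzene-1,2-diol
Conditions: BBr3 (8 equiv), CH2Cl2, −78 °C to rt; then MeOH, H2O, 0 °C, under argon
Reagents that add atoms: none
Why: Lewis acid–mediated cleavage of the four aryl methyl ethers: each methoxy oxygen coordinates to boron and bromide attacks the methyl carbon, and aqueous work-up hydrolyses the aryl borates. The diaryl ether and the saturated bridges are inert, and there is no stereocentre to disturb.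

## Compound list

1 | 2,3-dimethoxybenzyl alcohol | COc1cccc(CO)c1OC | starting material
2 | (2,3-dimethoxybenzyl)triphenylphosphonium bromide | [Br-].COc1cccc(C[P+](c2ccccc2)(c2ccccc2)c2ccccc2)c1OC | intermediate
3 | 3-(benzyloxy)-4-methoxybenzaldehyde | COc1ccc(C=O)cc1OCc1ccccc1 | starting material
4 | (2,3-dimethoxybenzylidene)triphenylphosphorane (ylide) | COc1cccc(C=P(c2ccccc2)(c2ccccc2)c2ccccc2)c1OC | intermediate (not isolated)
5 | 2-(benzyloxy)-4-[2-(2,3-dimethoxyphenyl)ethenyl]-1-methoxybenzene (E/Z mixture) | COc1ccc(C=Cc2cccc(OC)c2OC)cc1OCc1ccccc1 | intermediate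
6 | 5-[2-(2,3-dimethoxyphenyl)ethyl]-2-methoxyphenol | COc1ccc(CCc2cccc(OC)c2OC)cc1O | intermediate
7 | 4-fluorobenzaldehyde | O=Cc1ccc(F)cc1 | starting material
8 | 4-{5-[2-(2,3-dimethoxyphenyl)ethyl]-2-methoxyphenoxy}benzaldehyde | COc1ccc(CCc2cccc(OC)c2OC)cc1Oc1ccc(C=O)cc1 | intermediate
9 | (4-{5-[2-(2,3-dimethoxyphenyl)ethyl]-2-methoxyphenoxy}phenyl)methanol | COc1ccc(CCc2cccc(OC)c2OC)cc1Oc1ccc(CO)cc1 | intermediate
10 | 2-[4-(bromomethyl)phenoxy]-4-[2-(2,3-dimethoxyphenyl)ethyl]-1-methoxybenzene | COc1ccc(CCc2cccc(OC)c2OC)cc1Oc1ccc(CBr)cc1 | intermediate
11 | 4-methoxy-6-methyl-2H-pyran-2-one | COC1=CC(=O)OC(C)=C1 | starting material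
12 | 6-(lithiomethyl)-4-methoxy-2H-pyran-2-one (extended enolate) | COC1=CC(=O)OC(C[Li])=C1 | intermediate (not isolated)
13 | 6-[2-(4-{5-[2-(2,3-dimethoxyphenyl)ethyl]-2-methoxyphenoxy}phenyl)ethyl]-4-methoxy-2H-pyran-2-one | COC1=CC(=O)OC(CCc2ccc(Oc3cc(CCc4cccc(OC)c4OC)ccc3OC)cc2)=C1 | intermediate
14 | ethynyl p-tolyl sulfone | Cc1ccc(S(=O)(=O)C#C)cc1 | starting material
15 | racemic 1-[2-(4-{5-[2-(2,3-dimethoxyphenyl)ethyl]-2-methoxyphenoxy}phenyl)ethyl]-8-methoxy-6-[(4-methylphenyl)sulfonyl]-2-oxabicyclo[2.2.2]octa-5,7-dien-3-one | O=C1OC2(CCc3ccc(Oc4cc(CCc5cccc(OC)c5OC)ccc4OC)cc3)C=C(OC)C1C=C2S(=O)(=O)c1ccc(C)cc1 | intermediate (not isolated)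
16 | 2-[2-(4-{5-[2-(2,3-dimethoxyphenyl)ethyl]-2-methoxyphenoxy}phenyl)ethyl]-4-methoxy-1-[(4-methylphenyl)sulfonyl]benzene | COc1ccc(S(=O)(=O)c2ccc(C)cc2)c(CCc2ccc(Oc3cc(CCc4cccc(OC)c4OC)ccc3OC)cc2)c1 | intermediate
17 | 4-[2-(2,3-dimethoxyphenyl)ethyl]-1-methoxy-2-{4-[2-(3-methoxyphenyl)ethyl]phenoxy}benzene | COc1cccc(CCc2ccc(Oc3cc(CCc4cccc(OC)c4OC)ccc3OC)cc2)c1 | intermediate
18 | 3-[2-(4-hydroxy-3-{4-[2-(3-hydroxyphenyl)ethyl]phenoxy}phenyl)ethyl]benzene-1,2-diol | Oc1cccc(CCc2ccc(Oc3cc(CCc4cccc(O)c4O)ccc3O)cc2)c1 | target

## Step count and least certain steps

Total: 10 steps. Longest linear sequence: 10 steps (1 to 18); compounds 3, 7, 11 and 14 enter as purchased materials.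

**Step 8 (key step).** The most likely failure is thermal oligomerisation of the alkynyl sulfone outrunning cycloaddition to the partly aromatic, sluggish pyrone diene. A second possibility is conjugate addition of pyrone C3 to the alkyne that does not go on to ring closure. Either would leave 13 largely unreacted or divert it to open-chain vinyl sulfones. The fallback keeps the ring construction but changes the two-carbon partner and the way its activating group is removed. It sets out from 13, which is heated with an excess of methyl propiolate (a thermally robust dienophile, usable at 170–180 °C in a sealed tube) to give, after loss of carbon dioxide, methyl 2-[2-(4-{5-[2-(2,3-dimethoxyphenyl)ethyl]-2-methoxyphenoxy}phenyl)ethyl]-4-methoxybenzoate F1. Saponification with LiOH in THF–MeOH–H2O gives 2-[2-(4-{5-[2-(2,3-dimethoxyphenyl)ethyl]-2-methoxyphenoxy}phenyl)ethyl]-4-methoxybenzoic acid F2. Protodecarboxylation with catalytic Cu2O and 1,10-phenanthroline in NMP–quinoline at 170 °C then removes the carboxyl group, and the route is rejoined at 17, bypassing 16 and step 9.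

**Step 9.** The radical anion may fragment at the tolyl–sulfur bond instead of the ring A–sulfur bond, leaving a sulfinic acid on ring A, or the reduction may stall on the passivated metal surface. The fallback replaces electron-transfer cleavage by hydrogenolysis of both C–S bonds, so the question of which bond breaks does not arise. It sets out from 16, which is reduced with LiAlH4–TiCl4 in THF to the diaryl sulfide 2-[2-(4-{5-[2-(2,3-dimethoxyphenyl)ethyl]-2-methoxyphenoxy}phenyl)ethyl]-4-methoxy-1-[(4-methylphenyl)sulfanyl]benzene F3. Desulfurisation of F3 with Raney Ni in refluxing EtOH returns to the route at 17.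

**Step 7.** Proton transfer from product 13 to the anion 12 can lead to a second benzylation at the same carbon. Competing metalation at pyrone C3 and addition of the amide base or of 12 to a lactone carbonyl would also consume material, and the labile bromide 10 may decompose before it is alkylated. The fallback builds the pyrone ring from a carboxylic ester instead of alkylating a preformed pyrone. It sets out from aldehyde 8:
- Horner–Wadsworth–Emmons olefination with triethyl phosphonoacetate and NaH in THF gives ethyl (E)-3-(4-{5-[2-(2,3-dimethoxyphenyl)ethyl]-2-methoxyphenoxy}phenyl)prop-2-enoate F4.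
- Hydrogenation over 10% Pd/C gives ethyl 3-(4-{5-[2-(2,3-dimethoxyphenyl)ethyl]-2-methoxyphenoxy}phenyl)propanoate F5.
- Claisen condensation of F5 with the dianion of methyl acetoacetate (NaH, then n-BuLi, THF, 0 °C) gives methyl 7-(4-{5-[2-(2,3-dimethoxyphenyl)ethyl]-2-methoxyphenoxy}phenyl)-3,5-dioxoheptanoate F6.
- Lactonisation with DBU in refluxing toluene gives 6-[2-(4-{5-[2-(2,3-dimethoxyphenyl)ethyl]-2-methoxyphenoxy}phenyl)ethyl]-4-hydroxy-2H-pyran-2-one F7.
- O-Methylation of F7 with Me2SO4 and K2CO3 in acetone returns to the route at 13.

## Further compounds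

F1 | step 8 | methyl 2-[2-(4-{5-[2-(2,3-dimethoxyphenyl)ethyl]-2-methoxyphenoxy}phenyl)ethyl]-4-methoxybenzoate | COC(=O)c1ccc(OC)cc1CCc1ccc(Oc2cc(CCc3cccc(OC)c3OC)ccc2OC)cc1
F2 | step 8 | 2-[2-(4-{5-[2-(2,3-dimethoxyphenyl)ethyl]-2-methoxyphenoxy}phenyl)ethyl]-4-methoxybenzoic acid | OC(=O)c1ccc(OC)cc1CCc1ccc(Oc2cc(CCc3cccc(OC)c3OC)ccc2OC)cc1
F3 | step 9 | 2-[2-(4-{5-[2-(2,3-dimethoxyphenyl)ethyl]-2-methoxyphenoxy}phenyl)ethyl]-4-methoxy-1-[(4-methylphenyl)sulfanyl]benzene | COc1ccc(Sc2ccc(C)cc2)c(CCc2ccc(Oc3cc(CCc4cccc(OC)c4OC)ccc3OC)cc2)c1
F4 | step 7 | ethyl (E)-3-(4-{5-[2-(2,3-dimethoxyphenyl)ethyl]-2-methoxyphenoxy}phenyl)prop-2-enoate | CCOC(=O)/C=C/c1ccc(Oc2cc(CCc3cccc(OC)c3OC)ccc2OC)cc1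
F5 | step 7 | ethyl 3-(4-{5-[2-(2,3-dimethoxyphenyl)ethyl]-2-methoxyphenoxy}phenyl)propanoate | CCOC(=O)CCc1ccc(Oc2cc(CCc3cccc(OC)c3OC)ccc2OC)cc1
F6 | step 7 | methyl 7-(4-{5-[2-(2,3-dimethoxyphenyl)ethyl]-2-methoxyphenoxy}phenyl)-3,5-dioxoheptanoate | COC(=O)CC(=O)CC(=O)CCc1ccc(Oc2cc(CCc3cccc(OC)c3OC)ccc2OC)cc1
F7 | step 7 | 6-[2-(4-{5-[2-(2,3-dimethoxyphenyl)ethyl]-2-methoxyphenoxy}phenyl)ethyl]-4-hydroxy-2H-pyran-2-one | OC1=CC(=O)OC(CCc2ccc(Oc3cc(CCc4cccc(OC)c4OC)ccc3OC)cc2)=C1
A1 | alternative 1 | 3-[2-(4-methoxy-3-{4-[2-(3-methoxyphenyl)ethyl]phenoxy}phenyl)ethyl]benzene-1,2-diol | Oc1cccc(CCc2ccc(OC)c(Oc3ccc(CCc4cccc(OC)c4)cc3)c2)c1O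
A2 | alternative 1 | 2,5-dimethoxy-2-{2-[3-(4-methoxy-3-{4-[2-(3-methoxyphenyl)ethyl]phenoxy}phenyl)propyl]-1,3-dioxolan-2-yl}oxolane (mixture of diastereomers) | COC1CCC(OC)(O1)C1(CCCc2ccc(OC)c(Oc3ccc(CCc4cccc(OC)c4)cc3)c2)OCCO1
A3 | alternative 1 | 8-(4-methoxy-3-{4-[2-(3-methoxyphenyl)ethyl]phenoxy}phenyl)-4,5-dioxooctanal | O=CCCC(=O)C(=O)CCCc1ccc(OC)c(Oc2ccc(CCc3cccc(OC)c3)cc2)c1
A4 | alternative 2 | 4-[2-(2,3-dimethoxyphenyl)ethyl]-2-{4-[2-(3-methoxyphenyl)ethyl]phenoxy}phenol | COc1cccc(CCc2ccc(Oc3cc(CCc4cccc(OC)c4OC)ccc3O)cc2)c1
A5 | alternative 2 | 1-{4-[2-(3-methoxyphenyl)ethyl]phenoxy}propan-2-one | CC(=O)COc1ccc(CCc2cccc(OC)c2)cc1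
A6 | alternative 2 | 2-[2-(2,3-dimethoxyphenyl)ethyl]-1,3-bis(dimethylamino)trimethinium hexafluorophosphate | CN(C)C=C(CCc1cccc(OC)c1OC)C=[N+](C)C.F[P-](F)(F)(F)(F)F
A7 | alternative 3 | 2-methoxy-6-[2-(4-methoxy-3-{4-[2-(3-methoxyphenyl)ethyl]phenoxy}phenyl)ethyl]phenol | COc1cccc(CCc2ccc(Oc3cc(CCc4cccc(OC)c4O)ccc3OC)cc2)c1
A8 | alternative 3 | [2-(4-methoxy-3-{4-[2-(3-methoxyphenyl)ethyl]phenoxy}phenyl)ethyl]magnesium bromide | COc1cccc(CCc2ccc(Oc3cc(CC[Mg]Br)ccc3OC)cc2)c1
A9 | alternative 3 | 3-methoxybenzyne (1,2-didehydro-3-methoxybenzene) | COC1=CC=CC#C1
A10 | alternative 3 | 3-fluoroanisole | COc1cccc(F)c1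
A11 | alternative 3 | 2-fluoro-6-methoxyphenyllithium | COc1cccc(F)c1[Li]
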